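Remark on conventions: all intermediates carry the daucane locants of the target (C1 quaternary fusion carbon, C2 carbinol, C3 methylene, C4 isopropyl carbinol, C5 fusion CH, C6 ester carbon, C7–C10 the rest of the seven-membered ring); α and β are the ring faces as in the target, where the C1 methyl is β; commercial (R)-carvone is taken as enantiopure.

## Analysis of the target

The target is a trans-fused bicyclo[5.3.0]decane (hydroazulene). Its five-membered ring is C1–C5. Its seven-membered ring is C1, C5, C6, C7, C8, C9, C10, with one trisubstituted alkene C8=C9 that must be cis within the ring. There are five contiguous stereocentres: C1 (R, quaternary, methyl β), C2 (S, hydroxyl α), C4 (R, hydroxyl β, isopropyl α), C5 (S, hydrogen α) and C6 (S, aroyloxy α). The C1 methyl and H5 are trans. The C4 hydroxyl is cis to the C1 methyl and to the C5–C6 bond. The C2 hydroxyl is trans to the methyl and 1,3-trans to the C4 hydroxyl, and the C6 oxygen is anti to the C4 hydroxyl. The sensitive points are the tertiary C4 alcohol (dehydration; retro-aldol or E1cB loss in every β-hydroxy carbonyl precursor), the phenolic ester, and the homoallylic alkene. Three things make the synthesis hard. The quaternary C1 is flanked by two stereocentres. The C4 hydroxyl lies on the more crowded face, syn to the angular methyl and to C6, so simple steric approach control from the bicycle puts it on the wrong side. Of three hydroxyls only the one at C6 is acylated. The strategy rests on one feature: C1 with its methyl, oxygenated C2, C3, C4 with its three-carbon branch, C5 and the exocyclic C6 make up a methyl cyclopentanecarboxylate with exactly the ten carbons of carvone after a one-carbon ring contraction.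

## Retrosynthetic reasoning

29 is traced to 28 by removing two silyl groups, and 28 to the diol 23 and the acid 26 by cutting the C6–O acyl bond. In 23 the only free acylable hydroxyl is the secondary one at C6: the C4 hydroxyl is tertiary and the C2 hydroxyl is silylated, so no selectivity problem remains at the last C–O bond.

23 is cut at C8=C9 to the diene 22. A ring closure at C6–C7 from a preformed (Z)-C7–C10 allylic unit was rejected: an allylic metal at C7 would add to a C6 aldehyde through C9 (SE2′) and close a five-membered ring. That trisubstituted alkene would also not survive the peracid needed earlier. Metathesis at C8=C9 is neutral, tolerates the free hydroxyls, and the ring itself enforces the cis alkene.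

22 is cut at C6–C7 to the β-hydroxy aldehyde 21 and a three-carbon allylic nucleophile carrying the C8 methyl. The forward addition must set C6. The C4 hydroxyl is cis to the formyl group, so a metal chelate can form, and its convex face leads to the required 6S carbinol.

21 is taken back through 20 and 19 to the β-hydroxy ester 18 by oxidation-level changes, and the allyl group of 19 to the terminal alkyne of 18. The alkyne is an alkene surrogate that is blind to the peracid and to the selenium chemistry used before.

18 is cut at the C4–O bond by way of the epoxy ester 16 and the tetrasubstituted enoate 15. With C4 and C5 both planar in 15, the face of oxygen delivery is decided by C1 and C2 and not by C5, which would direct it to the wrong side. Reductive cleavage of the Cα–O bond of 16 then leaves the C4 oxygen in place, and C5 is set thermodynamically.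

15 is traced to 12 by removing the C4=C5 unsaturation. The forward step is an ester α-selenenylation and syn-elimination that can only run toward C4, because C1 is quaternary.

12 is traced through 11 to the ketone 10 by cutting the C2–H bond. Substrate bias at this ketone is ambiguous (methyl against a propargylic arm on C1), so the forward reduction is placed under reagent control.

10 is cut at C1–C10 to the keto ester 9 and a silyl-capped propargylic electrophile. The more substituted enolate of 9 is alkylated anti to the C5 ester. This is the relay that transfers the stereochemical information of C4 through C5 to the quaternary C1.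

9 is traced to 6 by oxidation at C2, equilibration of C1 and C5 to the all-trans arrangement, and saturation of the isopropenyl group. From this point only C4, which comes unchanged from carvone, needs to be correct.

6 is cut at C1–C5, which reopens the six-membered α-chloro ketone 4. This is the key disconnection: a Favorskii contraction turns the carvone carbonyl carbon into C6 and forms the cyclopentane.

4 is taken back through 3 and 2 to 1 by silylation, chloride opening of the epoxide and nucleophilic epoxidation.

## Alternatives that were turned down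

Alternative 1: The five-membered ring is disconnected at C3–C4 back to the furan A1, (5-isopropyl-3-methylfuran-2-yl)methanol.
- Forward key step: A1, water and a chiral phosphoric acid. Ionisation at the carbinol carbon, addition of water at the isopropyl-bearing furan carbon, ring opening and a conrotatory 4π closure would give the cyclopentenone A2, (R)-4-hydroxy-4-isopropyl-2-methylcyclopent-2-en-1-one.
- For: A2 already holds the C4 tertiary carbinol, the C2 ketone and the C1 methyl on an enone ready for conjugate addition at C5 and enolate alkylation at C1. On the C4 carbinol it is clearly stronger than the chosen route, which spends five operations on that one centre.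
- Against: the cascade must start from a primary furfuryl cation, the least stabilised case and the one most prone to polymerisation. Water must add to the substituted, hindered furan position. The carbinol carbon has no substituent, so there is no 4,5-trans relay and the absolute configuration rests entirely on the ion pair. A 4-hydroxycyclopentenone also loses water readily through its dienolate.
- Comparison: the chosen route takes its absolute configuration from the chiral pool and puts its risk in a ring contraction of a well-known type. It pays for this with length.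

Alternative 2: The seven-membered ring is disconnected at C1–C10 (retro-Cope, reforming C6–C8) to the cis-divinylcyclopropane A3, which carries a vinyl group on C8 and the cyclopentenyl unit on C6.
- Forward key step: warming A3 gives, through a boat transition state, the bicyclic diene A4 with alkenes at C5=C6 and C8=C9 and the quaternary C1 formed.
- For: ring closure, the quaternary centre and the cis C8=C9 alkene come in one stereospecific step. In ring construction this is stronger than allylation plus metathesis.
- Against: the configuration at C1 is dictated by the cyclopropane configuration relative to the remote C2 and C4 centres, so A3 needs a diastereoselective cyclopropanation without a nearby control element. The new bond forms at a fully substituted alkene carbon. A4 then needs anti-Markovnikov hydration of C5=C6 on a defined face in the presence of a second trisubstituted alkene (C8=C9), which sets both C5 and C6 in one poorly differentiated step.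
- Comparison: the chosen route sets C5 by equilibration and C6 by chelation on separate occasions, and its only polyene problem is solved by carrying an alkyne.

Alternative 3: The five-membered ring is kept and C1–CH3 and C5–C6 are disconnected from the enone A5, tert-butyl 2-[5-(tert-butyldimethylsilyloxy)-3-oxocyclopent-1-en-1-yl]acetate.
- Forward key step: Me2CuLi adds to C1 anti to the silyloxy group and the enolate is trapped with formaldehyde, giving A6 with quaternary C1, the C2 silyl ether and a C5 hydroxymethyl group.
- For: anti addition next to the silyloxy group and trans trapping are well-established relays. C2 has its final configuration from the start. A later isopropyl addition to the C4 ketone anti to C5 would put the C4 hydroxyl on the correct, hindered face. On C2 and C4 it is stronger than the chosen route.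
- Against: conjugate addition to a β,β-disubstituted enone next to a silyloxy group is slow. The formaldehyde aldol product dehydrates easily to the α-methylene ketone. A5 itself needs an enantioselective preparation. The isopropyl group must be added to a ketone with two enolisable flanks. C7 and C8 still have to be built before any ring closure.
- Comparison: the chosen route draws every carbon of the five-membered ring, the isopropyl group included, from one cheap terpene with its configuration already in place.

Key step: step 4

## Route

Step 1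
Reactants: 1 (R)-carvone
Product: 2 (1R,4R,6R)-1-methyl-4-(prop-1-en-2-yl)-7-oxabicyclo[4.1.0]heptan-2-one (oxirane trans to the isopropenyl group)
Conditions: 30% H2O2, NaOH (0.3 equiv), MeOH, 0 °C
Reagents that add atoms: hydrogen peroxide, OO
Why: Weitz–Scheffer nucleophilic epoxidation of the enone; hydroperoxide adds anti to the pseudo-equatorial isopropenyl group, so both oxirane centres are set by C5 of carvone, and the isolated isopropenyl alkene does not react with the nucleophilic oxidant.

Step 2
Reactants: 2 carvone epoxide
Product: 3 (2S,3R,5R)-2-chloro-3-hydroxy-2-methyl-5-(prop-1-en-2-yl)cyclohexan-1-one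
Conditions: LiCl (4 equiv), CF3CO2H (1.5 equiv), THF, rt
Reagents that add atoms: lithium chloride, [Li+].[Cl-]
Why: Acid-assisted trans-diaxial opening of the α,β-epoxy ketone by chloride at the carbonyl-flanked tertiary carbon with inversion; chlorine ends cis to the isopropenyl group and the carbinol keeps its configuration.

Step 3
Reactants: 3 chlorohydrin
Product: 4 (2S,3R,5R)-2-chloro-2-methyl-5-(prop-1-en-2-yl)-3-(triethylsilyloxy)cyclohexan-1-one
Conditions: Et3SiCl (1.3 equiv), imidazole, DMAP (cat.), DMF, 0 °C → rt
Reagents that add atoms: chlorotriethylsilane, CC[Si](Cl)(CC)CC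
Why: Standard silylation; the ether prevents re-closure of the chlorohydrin to the epoxide under the basic conditions of step 4 and is labile enough to be removed oxidatively in step 5.

Step 4
Reactants: 4 silylated chlorohydrin
Product: 6 methyl (1R,2S,3R,5R)-2-methyl-5-(prop-1-en-2-yl)-3-(triethylsilyloxy)cyclopentane-1-carboxylate, via cyclopropanone 5 (not isolated)
Conditions: NaOMe (2 equiv), MeOH, −10 → 0 °C
Reagents that add atoms: sodium methoxide, C[O-].[Na+]
Why: Favorskii rearrangement, the closest known type being the contraction of terpene-derived 2-chloro-3-alkoxycyclohexanones to cyclopentanecarboxylates. Methoxide removes a proton from the α′ methylene (future C5) and the enolate displaces the axial tertiary chloride (future C1) from the rear in a 3-exo-tet closure, which forms the C1–C5 bond and gives cyclopropanone 5. Inversion at the chlorine-bearing carbon leaves its methyl β and places the carbonyl bridge on the α face, syn to the isopropenyl group. Methoxide adds to the strained carbonyl and the hemiketal opens toward the methyl-bearing carbon, where the developing carbanion is stabilised inductively by the neighbouring silyloxy group and is protonated by methanol with retention, so the old ketone carbon becomes the C6 ester on C5 and the five-membered ring remains. The configuration at C5 is fixed by the face of the cyclopropanone, that is by the C–Cl configuration relayed from the isopropenyl centre through the epoxide; the configuration at C1 is fixed by the retentive protonation. The step needs enolisation at α′ in preference to methoxide attack at the carbonyl or at silicon, a concerted displacement and not an oxyallyl cation, and opening toward C1. These are secured by the anti-periplanar axial chloride held by the equatorial isopropenyl anchor, by the low temperature, and by the β-silyloxy substituent.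

Step 5
Reactants: 6 Favorskii ester
Product: 7 methyl (1R,2S,5R)-2-methyl-3-oxo-5-(prop-1-en-2-yl)cyclopentane-1-carboxylate
Conditions: CrO3, H2SO4, H2O/acetone, 0 °C
Reagents that add atoms: none
Why: Jones oxidation applied directly to the triethylsilyl ether: aqueous acid cleaves the Si–O bond and hexavalent chromium oxidises the freed secondary alcohol in the same flask; ester and isopropenyl group tolerate the short exposure at 0 °C.

Step 6
Reactants: 7 cis keto ester
Product: 9 methyl (1S,2R,5S)-2-methyl-3-oxo-5-(propan-2-yl)cyclopentane-1-carboxylate, via all-trans isopropenyl keto ester 8 (not isolated)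
Conditions: NaOMe (0.3 equiv), MeOH/benzene, 40 °C; AcOH (0.3 equiv); then RhCl(PPh3)3 (5 mol %), H2 (1 atm), rt
Reagents that add atoms: none
Why: Base equilibration through the ketone enolate (C1) and the ester enolate (C5) gives the all-trans arrangement, in which the ester is trans to the carvone-derived C4 substituent. Homogeneous hydrogenation with RhCl(PPh3)3 then saturates the 1,1-disubstituted alkene without double-bond migration, so C4 is not scrambled.

Step 7
Reactants: 9 all-trans keto ester
Product: 10 methyl (1S,2R,5S)-2-methyl-3-oxo-5-(propan-2-yl)-2-[3-(trimethylsilyl)prop-2-yn-1-yl]cyclopentane-1-carboxylate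
Conditions: LiN(SiMe3)2 (0.95 equiv), THF, 0 °C → rt, 3 h; DMPU, Me3SiC≡CCH2Br, −20 °C → rt
Reagents that add atoms: 3-bromo-1-(trimethylsilyl)prop-1-yne, C[Si](C)(C)C#CCBr
Why: Alkylation of the thermodynamic, tetrasubstituted lithium enolate, formed by proton exchange with a small excess of ketone. The propargylic bromide approaches C1 anti to the adjacent C5 ester, which sets the quaternary centre (C10 α, methyl β). The silyl cap removes the acidic alkyne proton ahead of step 10.

Step 8
Reactants: 10 propargylated ketone
Product: 11 methyl (1S,2R,3S,5S)-3-hydroxy-2-methyl-5-(propan-2-yl)-2-[3-(trimethylsilyl)prop-2-yn-1-yl]cyclopentane-1-carboxylate (2α-alcohol)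
Conditions: (R)-2-methyl-CBS-oxazaborolidine (0.3 equiv), catecholborane (1.8 equiv), toluene, −78 → −40 °C
Reagents that add atoms: none
Why: Corey–Bakshi–Shibata reduction; the catalyst distinguishes the quaternary C1 flank from the C3 methylene, and the (R)-oxazaborolidine delivers hydride to the β face, giving the S carbinol (hydroxyl α, cis to the C10 arm) under reagent control. Catecholborane leaves ester and alkyne untouched.

Step 9
Reactants: 11 2α-alcohol
Product: 12 methyl (1S,2R,3S,5S)-3-(tert-butyldimethylsilyloxy)-2-methyl-5-(propan-2-yl)-2-[3-(trimethylsilyl)prop-2-yn-1-yl]cyclopentane-1-carboxylate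
Conditions: tBuMe2SiOTf, 2,6-lutidine, CH2Cl2, −78 → 0 °C
Reagents that add atoms: tert-butyldimethylsilyl trifluoromethanesulfonate, CC(C)(C)[Si](C)(C)OS(=O)(=O)C(F)(F)F
Why: Silylation of the hindered, neopentyl-type secondary alcohol with the silyl triflate; the bulky ether marks C2 for the rest of the route and later shields the α face.

Step 10
Reactants: 12 silyl ether
Product: 15 methyl (4S,5R)-4-(tert-butyldimethylsilyloxy)-5-methyl-2-(propan-2-yl)-5-[3-(trimethylsilyl)prop-2-yn-1-yl]cyclopent-1-ene-1-carboxylate, via phenylselanyl ester 13 (not isolated), via selenoxide 14 (not isolated)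
Conditions: LiN(iPr)2 (1.4 equiv), THF/HMPA, −78 → −30 °C; PhSeBr, −78 °C; then 30% H2O2, pyridine, CH2Cl2, 0 °C → rt
Reagents that add atoms: none
Why: Ester enolate selenenylation and selenoxide syn-elimination; selenium enters C5 on the less hindered β face, cis to the C4 hydrogen, and elimination can only run toward C4 because C1 is quaternary, which gives the tetrasubstituted C4=C5 enoate.

Step 11
Reactants: 15 enoate
Product: 16 methyl 4β,5β-epoxy-2α-(tert-butyldimethylsilyloxy)-1β-methyl-4α-(propan-2-yl)-1α-[3-(trimethylsilyl)prop-2-yn-1-yl]cyclopentane-5-carboxylate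
Conditions: mCPBA (3 equiv), 4,4′-thiobis(6-tert-butyl-3-methylphenol) (cat.), ClCH2CH2Cl, 60 °C
Reagents that add atoms: 3-chloroperoxybenzoic acid, OOC(=O)c1cccc(Cl)c1
Why: Prilezhaev epoxidation of a tetrasubstituted α,β-unsaturated ester under forcing conditions with a radical inhibitor. The peracid should approach the β face, anti to the C2 silyloxy group and the C1 propargylic arm, which sets C4. The silylalkyne is inert to peracid, which is why an alkyne and not an allyl group is carried at this stage.

Step 12
Reactants: 16 epoxy ester
Product: 18 methyl 2α-(tert-butyldimethylsilyloxy)-4β-hydroxy-1β-methyl-4α-(propan-2-yl)-1α-(prop-2-yn-1-yl)cyclopentane-5β-carboxylate, via silylalkynyl hydroxy ester 17 (not isolated)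
Conditions: SmI2 (2.5 equiv), THF/HMPA, Me2NCH2CH2OH, 0 °C; work-up; NaOMe (0.3 equiv), MeOH, 0 °C → rt
Reagents that add atoms: none
Why: Samarium diiodide reduction of an α,β-epoxy ester: electron transfer to the ester cleaves the Cα–O bond (C5–O) and leaves the C4–O bond and its configuration intact. The samarium enolate is protonated at C5, probably from the open β face, and methoxide then equilibrates C5 to the ester that is trans to the isopropyl group and hydrogen-bonded to the cis hydroxyl. Methoxide also cleaves the alkynyl C–Si bond.

Step 13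
Reactants: 18 alkynyl hydroxy ester
Product: 19 methyl 1α-allyl-2α-(tert-butyldimethylsilyloxy)-4β-hydroxy-1β-methyl-4α-(propan-2-yl)cyclopentane-5β-carboxylate
Conditions: H2 (1 atm), Pd/CaCO3 poisoned with Pb(OAc)2, quinoline, EtOAc, rt
Reagents that add atoms: none
Why: Lindlar semi-hydrogenation of the terminal alkyne gives the allyl group needed for metathesis; no other reducible group is present.

Step 14
Reactants: 19 allyl hydroxy ester
Product: 20 1α-allyl-2α-(tert-butyldimethylsilyloxy)-5β-(hydroxymethyl)-1β-methyl-4α-(propan-2-yl)cyclopentan-4β-ol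
Conditions: LiAlH4, THF, 0 °C
Reagents that add atoms: none
Why: Hydride reduction of the ester to the primary alcohol; the silyl ether and the isolated alkene are unaffected and C5 is no longer epimerisable.

Step 15
Reactants: 20 diol
Product: 21 1α-allyl-2α-(tert-butyldimethylsilyloxy)-4β-hydroxy-1β-methyl-4α-(propan-2-yl)cyclopentane-5β-carbaldehyde
Conditions: TEMPO (10 mol %), PhI(OAc)2, CH2Cl2, rt
Reagents that add atoms: none
Why: Oxoammonium (TEMPO) oxidation, selective for the primary alcohol; the tertiary C4 alcohol cannot be oxidised and the neutral medium avoids retro-aldol cleavage or dehydration of the β-hydroxy aldehyde.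

Step 16
Reactants: 21 β-hydroxy aldehyde
Product: 22 (6S)-carbinol: 1α-allyl-2α-(tert-butyldimethylsilyloxy)-5β-[(1S)-1-hydroxy-3-methylbut-3-en-1-yl]-1β-methyl-4α-(propan-2-yl)cyclopentan-4β-ol
Conditions: In powder, CH2=C(CH3)CH2Br, THF/H2O (1:1), rt
Reagents that add atoms: 3-bromo-2-methylprop-1-ene, CC(=C)CBr
Why: Indium-mediated Barbier allylation in aqueous medium forms C6–C7. Indium bridges the C4 hydroxyl and the aldehyde oxygen in a six-membered chelate cis-fused to the cyclopentane, and the allyl group adds to its convex face, away from C1 and C3, which should give the 6S carbinol.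

Step 17
Reactants: 22 diene diol
Product: 23 (1S,3R,3aS,4S,8aR)-1-(tert-butyldimethylsilyloxy)-6,8a-dimethyl-3-(propan-2-yl)-1,2,3,3a,4,5,8,8a-octahydroazulene-3,4-diol
Conditions: second-generation Grubbs catalyst (H2IMes)(PCy3)Cl2Ru=CHPh (5 mol %), CH2Cl2 (2 mM), 40 °C
Reagents that add atoms: none
Why: Ring-closing metathesis between the monosubstituted and the 1,1-disubstituted alkene closes the seven-membered ring at C8=C9; the ring enforces the cis alkene, the trans 1,5-arms can span it, and free hydroxyls are tolerated.

Step 18
Reactants: 24 4-hydroxybenzoic acid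
Product: 26 4-(tert-butyldimethylsilyloxy)benzoic acid, via silyl ester 25 (not isolated)
Conditions: tBuMe2SiCl (2.3 equiv), imidazole, DMF, rt; then AcOH/THF/H2O, rt
Reagents that add atoms: tert-butyl(chloro)dimethylsilane, CC(C)(C)[Si](C)(C)Cl
Why: Bis-silylation followed by selective hydrolysis of the labile silyl ester leaves the phenol as a silyl ether that falls in the final fluoride step.

Step 19
Reactants: 23 bicyclic diol; 26 4-(tert-butyldimethylsilyloxy)benzoic acid
Product: 28 (1S,3R,3aS,4S,8aR)-1-(tert-butyldimethylsilyloxy)-3-hydroxy-6,8a-dimethyl-3-(propan-2-yl)-1,2,3,3a,4,5,8,8a-octahydroazulen-4-yl 4-(tert-butyldimethylsilyloxy)benzoate, via mixed anhydride 27 (not isolated)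
Conditions: 2,4,6-Cl3C6H2COCl, Et3N, THF, rt; then 23, DMAP, toluene, 60 °C
Reagents that add atoms: none
Why: Yamaguchi esterification; the mixed anhydride acylates the secondary C6 hydroxyl with retention, the tertiary C4 hydroxyl does not react and the C2 hydroxyl is silylated.

Step 20
Reactants: 28 bis-silyl ester
Product: 29 (1S,3R,3aS,4S,8aR)-1,3-dihydroxy-6,8a-dimethyl-3-(propan-2-yl)-1,2,3,3a,4,5,8,8a-octahydroazulen-4-yl 4-hydroxybenzoate
Conditions: HF·pyridine, pyridine, THF, 0 °C → rt
Reagents that add atoms: none
Why: Fluoride cleaves the aryl and the secondary alkyl silyl ether in one operation under buffered, non-basic conditions that spare the aryl ester, the tertiary alcohol and the alkene.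

## Compound list

1 | (R)-carvone, (5R)-2-methyl-5-(prop-1-en-2-yl)cyclohex-2-en-1-one | CC1=CC[C@H](CC1=O)C(C)=C | starting material
2 | (1R,4R,6R)-1-methyl-4-(prop-1-en-2-yl)-7-oxabicyclo[4.1.0]heptan-2-one | CC(=C)[C@@H]1C[C@H]2O[C@@]2(C)C(=O)C1 | intermediate
3 | (2S,3R,5R)-2-chloro-3-hydroxy-2-methyl-5-(prop-1-en-2-yl)cyclohexan-1-one | CC(=C)[C@@H]1C[C@@H](O)[C@](C)(Cl)C(=O)C1 | intermediate
4 | (2S,3R,5R)-2-chloro-2-methyl-5-(prop-1-en-2-yl)-3-(triethylsilyloxy)cyclohexan-1-one | CC(=C)[C@@H]1C[C@@H](O[Si](CC)(CC)CC)[C@](C)(Cl)C(=O)C1 | intermediate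
5 | cyclopropanone: 1-methyl-4-(prop-1-en-2-yl)-2-(triethylsilyloxy)bicyclo[3.1.0]hexan-6-one, carbonyl bridge and isopropenyl α, methyl and silyloxy β | CC(=C)[C@@H]1C[C@@H](O[Si](CC)(CC)CC)[C@]2(C)C(=O)[C@H]12 | intermediate (not isolated)
6 | methyl (1R,2S,3R,5R)-2-methyl-5-(prop-1-en-2-yl)-3-(triethylsilyloxy)cyclopentane-1-carboxylate | COC(=O)[C@@H]1[C@H](C(C)=C)C[C@@H](O[Si](CC)(CC)CC)[C@H]1C | intermediate
7 | methyl (1R,2S,5R)-2-methyl-3-oxo-5-(prop-1-en-2-yl)cyclopentane-1-carboxylate | COC(=O)[C@@H]1[C@H](C(C)=C)CC(=O)[C@H]1C | intermediate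
8 | methyl (1S,2R,5R)-2-methyl-3-oxo-5-(prop-1-en-2-yl)cyclopentane-1-carboxylate (all-trans) | COC(=O)[C@H]1[C@H](C(C)=C)CC(=O)[C@@H]1C | intermediate (not isolated)
9 | methyl (1S,2R,5S)-2-methyl-3-oxo-5-(propan-2-yl)cyclopentane-1-carboxylate (all-trans) | COC(=O)[C@H]1[C@H](C(C)C)CC(=O)[C@@H]1C | intermediate
10 | methyl (1S,2R,5S)-2-methyl-3-oxo-5-(propan-2-yl)-2-[3-(trimethylsilyl)prop-2-yn-1-yl]cyclopentane-1-carboxylate | COC(=O)[C@H]1[C@H](C(C)C)CC(=O)[C@]1(C)CC#C[Si](C)(C)C | intermediate
11 | methyl (1S,2R,3S,5S)-3-hydroxy-2-methyl-5-(propan-2-yl)-2-[3-(trimethylsilyl)prop-2-yn-1-yl]cyclopentane-1-carboxylate | COC(=O)[C@H]1[C@H](C(C)C)C[C@H](O)[C@]1(C)CC#C[Si](C)(C)C | intermediate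
12 | methyl (1S,2R,3S,5S)-3-(tert-butyldimethylsilyloxy)-2-methyl-5-(propan-2-yl)-2-[3-(trimethylsilyl)prop-2-yn-1-yl]cyclopentane-1-carboxylate | COC(=O)[C@H]1[C@H](C(C)C)C[C@H](O[Si](C)(C)C(C)(C)C)[C@]1(C)CC#C[Si](C)(C)C | intermediate
13 | 5β-phenylselanyl derivative of 12 (selenium β, ester α at C5) | COC(=O)[C@]1([Se]c2ccccc2)[C@H](C(C)C)C[C@H](O[Si](C)(C)C(C)(C)C)[C@]1(C)CC#C[Si](C)(C)C | intermediate (not isolated)
14 | selenoxide of 13 | COC(=O)[C@]1([Se](=O)c2ccccc2)[C@H](C(C)C)C[C@H](O[Si](C)(C)C(C)(C)C)[C@]1(C)CC#C[Si](C)(C)C | intermediate (not isolated)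
15 | methyl (4S,5R)-4-(tert-butyldimethylsilyloxy)-5-methyl-2-(propan-2-yl)-5-[3-(trimethylsilyl)prop-2-yn-1-yl]cyclopent-1-ene-1-carboxylate | COC(=O)C1=C(C(C)C)C[C@H](O[Si](C)(C)C(C)(C)C)[C@]1(C)CC#C[Si](C)(C)C | intermediate
16 | 4β,5β-epoxide of 15 (isopropyl α at C4, ester α at C5) | COC(=O)[C@]12O[C@@]1(C(C)C)C[C@H](O[Si](C)(C)C(C)(C)C)[C@]2(C)CC#C[Si](C)(C)C | intermediate
17 | methyl 2α-(tert-butyldimethylsilyloxy)-4β-hydroxy-1β-methyl-4α-(propan-2-yl)-1α-[3-(trimethylsilyl)prop-2-yn-1-yl]cyclopentane-5α-carboxylate (kinetic C5 epimer) | COC(=O)[C@@H]1[C@](O)(C(C)C)C[C@H](O[Si](C)(C)C(C)(C)C)[C@]1(C)CC#C[Si](C)(C)C | intermediate (not isolated)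
18 | methyl 2α-(tert-butyldimethylsilyloxy)-4β-hydroxy-1β-methyl-4α-(propan-2-yl)-1α-(prop-2-yn-1-yl)cyclopentane-5β-carboxylate | COC(=O)[C@H]1[C@](O)(C(C)C)C[C@H](O[Si](C)(C)C(C)(C)C)[C@]1(C)CC#C | intermediate
19 | methyl 1α-allyl-2α-(tert-butyldimethylsilyloxy)-4β-hydroxy-1β-methyl-4α-(propan-2-yl)cyclopentane-5β-carboxylate | COC(=O)[C@H]1[C@](O)(C(C)C)C[C@H](O[Si](C)(C)C(C)(C)C)[C@]1(C)CC=C | intermediate
20 | 1α-allyl-2α-(tert-butyldimethylsilyloxy)-5β-(hydroxymethyl)-1β-methyl-4α-(propan-2-yl)cyclopentan-4β-ol | OC[C@H]1[C@](O)(C(C)C)C[C@H](O[Si](C)(C)C(C)(C)C)[C@]1(C)CC=C | intermediate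
21 | 1α-allyl-2α-(tert-butyldimethylsilyloxy)-4β-hydroxy-1β-methyl-4α-(propan-2-yl)cyclopentane-5β-carbaldehyde | O=C[C@H]1[C@](O)(C(C)C)C[C@H](O[Si](C)(C)C(C)(C)C)[C@]1(C)CC=C | intermediate
22 | 1α-allyl-2α-(tert-butyldimethylsilyloxy)-5β-[(1S)-1-hydroxy-3-methylbut-3-en-1-yl]-1β-methyl-4α-(propan-2-yl)cyclopentan-4β-ol | CC(=C)C[C@H](O)[C@H]1[C@](O)(C(C)C)C[C@H](O[Si](C)(C)C(C)(C)C)[C@]1(C)CC=C | intermediate
23 | (1S,3R,3aS,4S,8aR)-1-(tert-butyldimethylsilyloxy)-6,8a-dimethyl-3-(propan-2-yl)-1,2,3,3a,4,5,8,8a-octahydroazulene-3,4-diol | CC1=CC[C@]2(C)[C@@H]([C@@H](O)C1)[C@](O)(C(C)C)C[C@@H]2O[Si](C)(C)C(C)(C)C | intermediate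
24 | 4-hydroxybenzoic acid | O=C(O)c1ccc(O)cc1 | starting material
25 | tert-butyldimethylsilyl 4-(tert-butyldimethylsilyloxy)benzoate | CC(C)(C)[Si](C)(C)OC(=O)c1ccc(O[Si](C)(C)C(C)(C)C)cc1 | intermediate (not isolated)
26 | 4-(tert-butyldimethylsilyloxy)benzoic acid | CC(C)(C)[Si](C)(C)Oc1ccc(cc1)C(=O)O | intermediate
27 | 4-(tert-butyldimethylsilyloxy)benzoic 2,4,6-trichlorobenzoic anhydride | CC(C)(C)[Si](C)(C)Oc1ccc(cc1)C(=O)OC(=O)c1c(Cl)cc(Cl)cc1Cl | intermediate (not isolated)
28 | (1S,3R,3aS,4S,8aR)-1-(tert-butyldimethylsilyloxy)-3-hydroxy-6,8a-dimethyl-3-(propan-2-yl)-1,2,3,3a,4,5,8,8a-octahydroazulen-4-yl 4-(tert-butyldimethylsilyloxy)benzoate | CC1=CC[C@]2(C)[C@@H]([C@@H](OC(=O)c3ccc(O[Si](C)(C)C(C)(C)C)cc3)C1)[C@](O)(C(C)C)C[C@@H]2O[Si](C)(C)C(C)(C)C | intermediate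
29 | (1S,3R,3aS,4S,8aR)-1,3-dihydroxy-6,8a-dimethyl-3-(propan-2-yl)-1,2,3,3a,4,5,8,8a-octahydroazulen-4-yl 4-hydroxybenzoate | CC1=CC[C@]2(C)[C@@H]([C@@H](OC(=O)c3ccc(O)cc3)C1)[C@](O)(C(C)C)C[C@@H]2O | target

## Step count and least certain steps

Total step count: 20. Longest linear sequence: 19 steps from 1 to 29 (steps 1–17, 19 and 20); step 18 is a one-step side branch from 24.

**Step 4 (key step).** The likely failures are processes that compete with the cyclopropanone pathway:
- methanolysis of the silyl ether followed by re-closure to the epoxide;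
- ionisation to an oxyallyl cation or a semibenzilic pathway, which would erode the stereospecificity;
- loss of silyloxide from the C1 carbanion before it is protonated.

Fallback, from 2 back to the route at 9 (photochemical Wolff ring contraction in place of the Favorskii): the epoxide 2 would be opened reductively at Cα with the selenide reagent made from (PhSe)2 and NaBH4 in EtOH to give (2R,3R,5R)-3-hydroxy-2-methyl-5-(prop-1-en-2-yl)cyclohexan-1-one F1, which is silylated to its triethylsilyl ether F2. Kinetic deprotonation at the α′ methylene with LiN(SiMe3)2, trifluoroacetylation with 2,2,2-trifluoroethyl trifluoroacetate and detrifluoroacetylative diazo transfer (methanesulfonyl azide, Et3N) would give the α′-diazo ketone F3. Irradiation in methanol contracts the ring with retention at the migrating methyl-bearing carbon and gives 6 together with its C5 epimer F4. Steps 5 and 6 erase the configuration at C1 and C5, so both are carried on and converge at 9.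

**Step 7.** Incomplete equilibration of the enolate would lead to alkylation at the C3 methylene or to polyalkylation. Fallback, from 9 back to the route at 12 (regiospecific enolate generation from an isolated enol silane): 9 would be converted with Me3SiCl, NaI and Et3N in MeCN into the thermodynamic trimethylsilyl enol ether F5. This is alkylated with propargyl bromide and anhydrous benzyltrimethylammonium fluoride to give the terminal-alkyne ketone F6. F6 is reduced as in step 8 to the 2α-alcohol F7 and silylated as in step 9 to the silyl ether F8. Kinetic deprotonation of the alkyne C–H with LiN(iPr)2 (1.05 equiv, −78 °C) and quenching with Me3SiCl then gives 12.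

**Step 10.** The C5 hydrogen lies on the crowded α face between a quaternary carbon and the isopropyl-bearing carbon, so deprotonation may be slow or incomplete. Fallback, from 8 back to the route at 15 (alkene migration in place of dehydrogenation): step 6 would be stopped after the methoxide equilibration so that 8 is isolated. It is alkylated as in step 7 to the isopropenyl ketone F9, reduced as in step 8 to the isopropenyl 2α-alcohol F10 and silylated as in step 9 to the isopropenyl silyl ether F11. RhCl3·3H2O (cat.) in EtOH at 75 °C would then move the only alkene of F11 over two positions into conjugation with the ester, and the tetrasubstituted enoate 15 is the thermodynamic end point.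

**Step 11.** Facial selectivity may be poor, because the α face is shielded only by a homoallylic silyloxy group and a CH2 arm, and the hindered, electron-poor alkene may react slowly. Fallback, from 15 back to the route at 18 (hydroxyl-directed in place of sterically controlled epoxidation, with later correction of C2):
- 15 would be desilylated at oxygen with HF·pyridine to the 2α-hydroxy enoate F12 and oxidised with Dess–Martin periodinane to the 2-oxo enoate F13.
- F13 would be reduced with the (S)-oxazaborolidine and catecholborane to the 2β-hydroxy enoate F14, whose hydroxyl is cis to the C1 methyl.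
- Peracid epoxidation guided by this hydroxyl (Henbest) would give the β-epoxy alcohol F15.
- Samarium diiodide reduction and methoxide treatment as in step 12 would give the 2β,4β-dihydroxy ester F16.
- Oxidation of the secondary alcohol would give the 4β-hydroxy 2-ketone F17.
- Me4NBH(OAc)3 in AcOH/MeCN would deliver hydride from the C4 hydroxyl to the β face of C2 and give the 2α,4β-diol F18.
- Selective silylation of the secondary hydroxyl (tBuMe2SiOTf, 2,6-lutidine, −78 °C) gives 18.

**Step 16.** Addition without chelation in the aqueous medium would give mainly the C6 epimer. Fallback, from 21 back to the route at 28 (inversion at C6 during esterification): the epimeric 6R carbinol F19 would be cyclised as in step 17 to the 6-epi bicyclic diol F20. A Mitsunobu esterification of F20 with the acid 26 (PPh3, diisopropyl azodicarboxylate, toluene) would invert C6 and give 28 directly.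

## Further compounds

F1 | step 4 | (2R,3R,5R)-3-hydroxy-2-methyl-5-(prop-1-en-2-yl)cyclohexan-1-one | CC(=C)[C@@H]1C[C@@H](O)[C@@H](C)C(=O)C1
F2 | step 4 | triethylsilyl ether of F1 | CC(=C)[C@@H]1C[C@@H](O[Si](CC)(CC)CC)[C@@H](C)C(=O)C1
F3 | step 4 | 6-diazo-2-methyl-5-(prop-1-en-2-yl)-3-(triethylsilyloxy)cyclohexan-1-one (α′-diazo ketone from F2) | CC(=C)[C@@H]1C[C@@H](O[Si](CC)(CC)CC)[C@@H](C)C(=O)C1=[N+]=[N-]
F4 | step 4 | C5 epimer of 6 (ester β, trans to isopropenyl) | COC(=O)[C@H]1[C@H](C(C)=C)C[C@@H](O[Si](CC)(CC)CC)[C@H]1C
F5 | step 7 | methyl 2-methyl-5α-(propan-2-yl)-3-(trimethylsilyloxy)cyclopent-2-ene-1β-carboxylate (thermodynamic enol silane of 9) | COC(=O)[C@H]1[C@H](C(C)C)CC(O[Si](C)(C)C)=C1C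
F6 | step 7 | desilyl analogue of 10 (terminal alkyne) | COC(=O)[C@H]1[C@H](C(C)C)CC(=O)[C@]1(C)CC#C
F7 | step 7 | desilyl analogue of 11 (terminal alkyne, 2α-alcohol) | COC(=O)[C@H]1[C@H](C(C)C)C[C@H](O)[C@]1(C)CC#C
F8 | step 7 | desilyl analogue of 12 (terminal alkyne, 2α-silyl ether) | COC(=O)[C@H]1[C@H](C(C)C)C[C@H](O[Si](C)(C)C(C)(C)C)[C@]1(C)CC#C
F9 | step 10 | isopropenyl analogue of 10 | COC(=O)[C@H]1[C@H](C(C)=C)CC(=O)[C@]1(C)CC#C[Si](C)(C)C
F10 | step 10 | isopropenyl analogue of 11 | COC(=O)[C@H]1[C@H](C(C)=C)C[C@H](O)[C@]1(C)CC#C[Si](C)(C)C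
F11 | step 10 | isopropenyl analogue of 12 | COC(=O)[C@H]1[C@H](C(C)=C)C[C@H](O[Si](C)(C)C(C)(C)C)[C@]1(C)CC#C[Si](C)(C)C
F12 | step 11 | 2α-hydroxy enoate (15 without its O-silyl group) | COC(=O)C1=C(C(C)C)C[C@H](O)[C@]1(C)CC#C[Si](C)(C)C
F13 | step 11 | 2-oxo enoate | COC(=O)C1=C(C(C)C)CC(=O)[C@]1(C)CC#C[Si](C)(C)C
F14 | step 11 | 2β-hydroxy enoate | COC(=O)C1=C(C(C)C)C[C@@H](O)[C@]1(C)CC#C[Si](C)(C)C
F15 | step 11 | 4β,5β-epoxy 2β-alcohol | COC(=O)[C@]12O[C@@]1(C(C)C)C[C@@H](O)[C@]2(C)CC#C[Si](C)(C)C
F16 | step 11 | methyl 2β,4β-dihydroxy-1β-methyl-4α-(propan-2-yl)-1α-(prop-2-yn-1-yl)cyclopentane-5β-carboxylate | COC(=O)[C@H]1[C@](O)(C(C)C)C[C@@H](O)[C@]1(C)CC#C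
F17 | step 11 | methyl 4β-hydroxy-1β-methyl-2-oxo-4α-(propan-2-yl)-1α-(prop-2-yn-1-yl)cyclopentane-5β-carboxylate | COC(=O)[C@H]1[C@](O)(C(C)C)CC(=O)[C@]1(C)CC#C
F18 | step 11 | methyl 2α,4β-dihydroxy-1β-methyl-4α-(propan-2-yl)-1α-(prop-2-yn-1-yl)cyclopentane-5β-carboxylate | COC(=O)[C@H]1[C@](O)(C(C)C)C[C@H](O)[C@]1(C)CC#C
F19 | step 16 | C6 epimer of 22 (6R carbinol) | CC(=C)C[C@@H](O)[C@H]1[C@](O)(C(C)C)C[C@H](O[Si](C)(C)C(C)(C)C)[C@]1(C)CC=C
F20 | step 16 | C6 epimer of 23 | CC1=CC[C@]2(C)[C@@H]([C@H](O)C1)[C@](O)(C(C)C)C[C@@H]2O[Si](C)(C)C(C)(C)C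
A1 | alternative 1 | (5-isopropyl-3-methylfuran-2-yl)methanol | Cc1cc(C(C)C)oc1CO
A2 | alternative 1 | (R)-4-hydroxy-4-isopropyl-2-methylcyclopent-2-en-1-one | CC1=C[C@](O)(C(C)C)CC1=O
A3 | alternative 2 | cis-divinylcyclopropane: 1-methyl-1-vinyl-2-[silyloxy-substituted 2-methyl-5-isopropylcyclopent-1-enyl]cyclopropane | C=C[C@@]1(C)C[C@H]1C2=C(C)[C@@H](O[Si](C)(C)C(C)(C)C)C[C@@]2(O[Si](C)(C)C)C(C)C
A4 | alternative 2 | bicyclo[5.3.0]decadiene with C5=C6 and C8=C9 and quaternary C1 | CC1=CC[C@]2(C)C(=CC1)[C@](O[Si](C)(C)C)(C(C)C)C[C@@H]2O[Si](C)(C)C(C)(C)C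
A5 | alternative 3 | tert-butyl 2-[5-(tert-butyldimethylsilyloxy)-3-oxocyclopent-1-en-1-yl]acetate | O=C1C[C@H](O[Si](C)(C)C(C)(C)C)C(CC(=O)OC(C)(C)C)=C1
A6 | alternative 3 | cyclopentanone with quaternary C1, C2 silyl ether and C5 hydroxymethyl | O=C1C[C@H](O[Si](C)(C)C(C)(C)C)[C@](C)(CC(=O)OC(C)(C)C)[C@H]1CO
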